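A direct plan would build the chain by an alkyl–alkyl cross-coupling next to the ester: 3-bromopropanoic acid A1 would be esterified to 2-phenylethyl 3-bromopropanoate A2, zinc would be inserted to give the homoenolate A3, and palladium catalysis would join A3 to 1-bromodocosane A4.
Weak point, the esterification of the beta-bromo acid: A2 would sit one E1cB step from the acrylate, so heat and even a bicarbonate wash would erode it, and the step builds none of the chain.
Weak point, the alkyl–alkyl Negishi coupling: the docosyl–palladium intermediate would carry beta-hydrogens (docosene and docosane by beta-hydride elimination), the chelated homoenolate A3 would transmetalate slowly, and the more elaborate partner A2 would have to be used in excess.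
Weak point, the choice of fragments: stoichiometric zinc, a palladium catalyst and an air-free two-stage protocol would be spent on one unfunctionalised CH2–CH2 bond, with the C22 unit bought as a bromide although it is available in bulk as the natural acid.

**Retrosynthetic overview**
The feature used is the unbranched, unfunctionalised C25 acyl chain: from C2 to C25 no atom dictates polarity, so the C4–C5 bond is cut homolytically into two primary radicals, each masked as a carboxylic acid.
C1–C4 with the 2-phenylethyl ester comes from glutaric anhydride 1 and 2-phenylethanol 2 (ring-opening to half-ester 3); C5–C25 comes from natural docosanoic acid 4.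
A mixed Kolbe electrolysis extrudes one CO2 from each acid and joins henicosyl radical 5 to ester radical 6, giving target 7 (21 + 4 carbons = the C25 acyl chain) in one anodic operation.
No ring is formed and no stereocentre exists. No halide, organometal or palladium appears, and the symmetric by-products carry no or two ester groups, so the separation rests on polarity.

Key step: step 2

Remark: glutaric anhydride, 2-phenylethanol and docosanoic acid are taken as commercial bulk chemicals; the only ring of the target, the phenyl group, is bought with 2-phenylethanol.

Step 1
Reactants: 1 glutaric anhydride (1.0 equiv); 2 2-phenylethanol (1.05 equiv)
Product: 3 5-oxo-5-(2-phenylethoxy)pentanoic acid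
Conditions: 4-(dimethylamino)pyridine (5 mol %), toluene, 80 °C, 6 h; extract into aq NaHCO3, acidify (1 M HCl), extract (EtOAc)
Reagents that add atoms: none
Why: Alcoholysis of a cyclic anhydride under nucleophilic catalysis (acyl substitution via the N-acylpyridinium) should stop cleanly at the half-ester, because the carboxylic acid that is set free is not activated towards a second esterification; no stereocentre is formed.

Step 2
Reactants: 3 5-oxo-5-(2-phenylethoxy)pentanoic acid (4.0 equiv); 4 docosanoic acid (1.0 equiv)
Product: 7 2-phenylethyl pentacosanoate, via henicosyl radical 5 (not isolated), via 4-oxo-4-(2-phenylethoxy)butyl radical 6 (not isolated)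
Conditions: KOH (0.1 equiv per CO2H), acetone, 40 °C, undivided cell, reticulated vitreous carbon anode and cathode, rapid alternating polarity (square wave, 50 ms per half-cycle), constant current, 2 F per mol CO2H; evaporate, heptane/aq NaHCO3, SiO2 (hexane, then hexane/EtOAc 97:3), recrystallise from acetone
Reagents that add atoms: none
Why: Each carboxylate is oxidised by one electron at the anode, the acyloxy radicals lose CO2, and the primary radicals 5 and 6, formed side by side at high concentration in the layer at the electrode, recombine to the C4–C5 bond of 7 while the carboxyl protons leave as H2 at the counter-electrode. The closest known reaction type is the mixed Kolbe electrolysis of a fatty acid with an alkanedioic acid half-ester, the classical chain extension to long-chain esters, run here with the alternating-polarity waveform on carbon in acetone that is known for Kolbe coupling of functionalised acids. No ring is closed and no stereocentre is formed. The selectivity needed is cross-coupling over the two homo-couplings; it is statistical and is secured by the fourfold excess of the cheap half-ester 3, so that about four of five radicals 5 should meet a radical 6, and the symmetric by-products dotetracontane (no ester) and bis(2-phenylethyl) octanedioate (two esters) bracket 7 in polarity and should separate on silica. Chemoselectivity rests on substrate and medium: both radicals are primary and unstabilised, so further oxidation to cations is slow, the monoalkylbenzene ring is not electron-rich, and the alcohol-free, acid-buffered acetone offers the 2-phenylethyl ester no partner for ester interchange.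

**Compound list**
1 | glutaric anhydride (oxane-2,6-dione) | O=C1CCCC(=O)O1 | starting material
2 | 2-phenylethanol | OCCc1ccccc1 | starting material
3 | 5-oxo-5-(2-phenylethoxy)pentanoic acid (mono-2-phenylethyl glutarate) | OC(=O)CCCC(=O)OCCc1ccccc1 | intermediate
4 | docosanoic acid (behenic acid) | CCCCCCCCCCCCCCCCCCCCCC(=O)O | starting material
5 | henicosyl radical (not isolated) | [CH2]CCCCCCCCCCCCCCCCCCCC | intermediate
6 | 4-oxo-4-(2-phenylethoxy)butyl radical (not isolated) | [CH2]CCC(=O)OCCc1ccccc1 | intermediate
7 | 2-phenylethyl pentacosanoate | CCCCCCCCCCCCCCCCCCCCCCCCC(=O)OCCc1ccccc1 | target

Total step count: 2. Longest linear sequence: 2 steps (1 + 2 to 3, then 3 + 4 to 7). The route has only two steps, so both are ranked.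

Most likely to fail, first: step 2, the mixed Kolbe electrolysis.
- The long-chain carboxylate may be enriched at the anode, so that radical 5 pairs with its own kind more often than statistics predict.
- The radicals may be oxidised further to cations on the carbon surface, giving alkenes and oxygenated products instead of the C–C bond.
- The waxy product may coat the electrodes, so that the cell voltage climbs and the arene starts to be oxidised.

The fallback replaces the radical C4–C5 coupling by a three-component carbonylation that forms the C1–C2 bond and the ester C–O bond. It would set out from 2-phenylethanol 2, which with commercial 1-tetracosene F1 and CO (20 bar) under Pd(OAc)2 (1 mol %), 1,2-bis(di-tert-butylphosphinomethyl)benzene (4 mol %) and MeSO3H (10 mol %) in toluene at 90 °C should undergo linear-selective hydroalkoxycarbonylation. It comes back to the route directly at target 7.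

Second: step 1, the anhydride opening.
- Adventitious water may hydrolyse the anhydride to glutaric acid, a diacid that would enter the electrolysis as a third radical source.
- The amphiphilic half-ester may be lost in part during the acid–base extraction.
- Unreacted 2-phenylethanol may be carried on and oxidised at the anode.

The fallback differentiates the two carboxyl groups by a protecting group instead of by ring-opening. It would set out from 2-phenylethanol 2, which would be coupled with commercial 5-tert-butoxy-5-oxopentanoic acid F2 (N,N'-diisopropylcarbodiimide, catalytic 4-(dimethylamino)pyridine, CH2Cl2) to tert-butyl 2-phenylethyl pentanedioate F3. The tert-butyl ester would then be cleaved with CF3CO2H in CH2Cl2, which leaves the primary 2-phenylethyl ester untouched, and the sequence comes back to the route at half-ester 3.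

**Further compounds**
F1 | step 2 | 1-tetracosene | C=CCCCCCCCCCCCCCCCCCCCCCC
F2 | step 1 | 5-tert-butoxy-5-oxopentanoic acid | CC(C)(C)OC(=O)CCCC(=O)O
F3 | step 1 | tert-butyl 2-phenylethyl pentanedioate | CC(C)(C)OC(=O)CCCC(=O)OCCc1ccccc1
A1 | direct plan | 3-bromopropanoic acid | OC(=O)CCBr
A2 | direct plan | 2-phenylethyl 3-bromopropanoate | BrCCC(=O)OCCc1ccccc1
A3 | direct plan | bromo[3-oxo-3-(2-phenylethoxy)propyl]zinc | Br[Zn]CCC(=O)OCCc1ccccc1
A4 | direct plan | 1-bromodocosane | CCCCCCCCCCCCCCCCCCCCCCBr
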